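**Compound numbers used throughout**

1 ethyl acetoacetate · 2 ethyl butyrate · 3 ethyl 3,5-dioxooctanoate · 4 tetraethyl propane-1,1,3,3-tetracarboxylate · 5 diethyl 3,3'-methylenebis(5-butanoyl-2,4,6-trihydroxybenzoate) · 6 the corresponding bis-benzoic acid (not isolated) · 7 bis(3-butanoyl-2,4,6-trihydroxyphenyl)methane · 8 bis(dimethylaminomethyl) derivative of 7 · 9 butyrylphloroglucinol · 10 butyrylfilicinic acid · 11 target

## Analysis of the target

- **Ring system.** The target 11 is a linear tetramer of four six-membered carbocycles joined by three CH2 bridges. Ring A and ring D are enolised 2-acylcyclohexane-1,3,5-triones with a gem-dimethyl carbon (the butyrylfilicinic acid type). Ring B and ring C are hexasubstituted butyrylphloroglucinols.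
- **Numbering.** In ring B, C1 carries the CH2 to ring A, C2 an OH, C3 the central CH2, C4 an OH, C5 the butyryl group and C6 an OH. Ring C is numbered the same way towards ring D.
- **Stereochemistry.** There is no stereocentre, since each C(CH3)2 carbon carries two like groups. The molecule is constitutionally symmetric about the central CH2, and rings A and D can be written as several enol tautomers.
- **Sensitive groups.** The polyphenols are easily oxidised and the butyryl groups can be lost by retro-Claisen cleavage in hot alkali. The CH2 bridges are the most delicate part: in alkaline medium they are cleaved and redistributed (rottlerone-type change), and under acid and heat they can cyclodehydrate with a neighbouring enol.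
- **Difficulty.** The problem is not the carbon count but placing three bridges between four rings without the statistical oligomer mixtures that arise when monomers are condensed with formaldehyde. In each inner ring, C1 and C3 must also be told apart.
- **Feature the strategy rests on.** C3 of ring B and C3 of ring C each lie between hydroxylated C2 and C4 and are joined by the central CH2. These seven carbons are the skeleton of a propane-1,1,3,3-tetracarboxylate, which is compound 4, so the central bridge can be bought already placed between two malonate units.

## Retrosynthetic reasoning

**11 to 8 and two equivalents of 10.** The two outer bridges are cut between each outer CH2 and the end-ring carbon it is attached to. The CH2 stays on ring B and ring C as an aminomethyl group, which gives 8. This side is chosen because 10 has a single nucleophilic ring carbon and therefore cannot oligomerise. The electrophile is then an aromatic ortho-quinone methide, rather than a cross-conjugated methylene triketone on the end ring, which is more prone to self-reaction. Forward, each aminomethyl phenol of 8 must lose its amine and be captured at carbon by 10.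

**8 to 7.** The two C1–CH2N bonds are cut. C1 of ring B and of ring C are the only free ring carbons of 7, so aminomethylation has no regiochemical choice.

**10 to 9.** The two C–CH3 bonds at the gem-dimethyl carbon are cut. The end ring is then traced to a commercial acylphloroglucinol by dearomatising double C-methylation at one carbon.

**7 to 5 (via 6).** An ester is placed on C1 of each inner ring. It costs one hydrolysis and decarboxylation. In return it supplies the second active methylene needed for ring formation and keeps C1 blocked while the rings are made under basic conditions.

**5 to 4 and two equivalents of 3.** In ring B and in ring C the C1–C2 and C4–C5 bonds are cut, four bonds in all. C2, C3 and C4 of each ring together with the central CH2 are then 4. C1, C6 and C5 with the ester and the butyryl group are 3. Cutting here means the central bridge is never formed in the synthesis, and all six ring positions are set in one operation. Forward, each malonate unit of 4 must acylate both active methylenes of one molecule of 3.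

**3 to 1 and 2.** The C4–C5 bond of the octanoate chain is cut, which is the acylation of the terminal carbanion of the dianion of 1 by 2.

## Alternatives that were turned down

**Alternative 1:** Inner rings from pyranones.
- *Disconnection and key step.* Each inner ring is cut at C4–C5 and traced to a 4-hydroxypyran-2-one whose lactone carbonyl becomes C4. The monomeric pyranone A1 would be bridged at C3 with a one-carbon aldehyde to give the bis-pyranone A2. A magnesium alkoxide would then open both lactones, and the side-chain methylene between the two ketones would close onto the freed ester in a Claisen condensation to give the inner core A3, which is identical with 7.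
- *For.* The ring transformation is well established for single pyranones, and bridging at C3 of a 4-hydroxypyranone is easy. A3 arrives without a blocking group, so no decarboxylation is needed; on that point this route is stronger than the chosen one.
- *Against.* A1 needs polyanion acylation of a methylpyranone. The ring-opened chain can close in two ways, by Claisen to the phloroglucinol or by aldol to a resorcylate, and both halves must take the same path. A2 is a doubly vinylogous malonate adduct and can lose its bridge by retro-Michael cleavage in alkoxide. A3 is formed in base with free ring carbons, which are the conditions for redistribution of the bridge.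
- *Comparison.* The step count to 7 is about the same. The chosen route offers in exchange a purchased bridge, a ring closure with only one aromatising outcome, and fully substituted rings during the basic step.

**Alternative 2:** End rings closed last.
- *Disconnection and key step.* The ring carbonyl carbon between the butyryl-bearing carbon and the bridge-bearing carbon is removed from ring A and ring D. The precursor A4 carries two open 4,4-dimethyl-3,5,7-trioxodecyl arms on a hexakis(methoxymethyl)-protected inner core. Each arm would be C-carboxylated at its diketone methylene with a chloroformate, and a strong alkoxide base would then close the ketone alpha carbon onto the new ester to give the protected tetramer A5.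
- *For.* All three bridges are in place before the last C–C bonds form, so no bridge is made by a late intermolecular condensation. On control of connectivity in the final stage it is stronger than the chosen route.
- *Against.* A4 is long to make. Its 2,2-dimethyl-1,3-diketone units cannot enolise between the ketones and are cleaved by alkoxide. C- versus O-carboxylation is uncertain. The closing ester sits on a carbon that is deprotonated first and is therefore a poor electrophile. Six acetals must be put on hindered, chelated phenols and removed at the end.
- *Comparison.* It is longer, and its riskiest step comes last on the most valuable material. The chosen route takes its risk at step 2 on cheap compounds and uses a ready-made end ring.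

**Alternative 3:** Cyclobutenone benzannulation.
- *Disconnection and key step.* The C3–C4 and C1–C2 bonds of ring B and of ring C are cut. Heating the skipped bis-ynol ether A6 with two equivalents of the cyclobutenone A7 would open each four-membered ring to a vinylketene, which adds to one alkyne, reopens and electrocyclises (Danheiser benzannulation) to the inner core A8 as its bis(ethyl ether) bis(silyl ether).
- *For.* The cascade is neutral and thermal, so no bridge scrambling by base is possible. Regiochemistry follows from the polarity of ynol ether and ketene, and every oxygen is differentiated; on that point it is stronger than the chosen route.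
- *Against.* A6 has a doubly propargylic CH2 between two ynol ethers and should isomerise and decompose easily. A7 has an acidic CH between two carbonyls and should enolise or open prematurely. A8 needs cleavage of two aryl ethyl ethers by strong Lewis acid next to butyryl groups and a diarylmethane bridge. The target does not need differentiated oxygens.
- *Comparison.* More steps, fragile partners and a harsh deprotection stand against the chosen route, which uses stable, cheap components and a single ester as the only group to remove.

Key step: step 2

Remark: 11 is achiral and is treated as the tautomer drawn in its structure; all enol and keto forms of rings A and D are taken as equivalent.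

## Route

**Step 1**
Reactants: 1 ethyl acetoacetate; 2 ethyl butyrate
Product: 3 ethyl 3,5-dioxooctanoate
Conditions: LiN(i-Pr)2 (4.2 equiv), 1 (2.0 equiv), THF, 0 °C; then 2 (1.0 equiv), 0 °C to rt; 1 M HCl, 0 °C; used without distillation
Reagents that add atoms: none
Why: Claisen acylation of the dianion of a beta-keto ester, whose terminal carbanion is the more reactive site and attacks the ester carbonyl of 2; the second equivalent of dianion takes up the acidic proton of the product, and the cold work-up without distillation avoids lactonisation of 3 to a pyranone.

**Step 2**
Reactants: 3 ethyl 3,5-dioxooctanoate (2.2 equiv); 4 tetraethyl propane-1,1,3,3-tetracarboxylate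
Product: 5 diethyl 3,3'-methylenebis(5-butanoyl-2,4,6-trihydroxybenzoate)
Conditions: NaOEt (8 equiv), EtOH, 0 °C to reflux; toluene added and EtOH distilled off, 110 °C; then 1 M HCl, 0 °C
Reagents that add atoms: none
Why: In excess NaOEt the sodium diketonate of 3 should attack one ester carbonyl of a malonate unit of 4 through C4 (or through C2 from the small dianion population) with loss of ethoxide, and the second active methylene of the same molecule of 3 then acylates on the other ester of that malonate unit. This second acylation is a 6-exo-trig Claisen (Dieckmann-type) closure, once for ring B and once for ring C, which forms the C1–C2 and C4–C5 bonds of each ring, and the cyclohexane-1,3,5-triones so formed enolise to the benzene rings. The closest known reaction type is the alkoxide-mediated condensation of malonic esters with 3-oxoglutarate-type bis-nucleophiles to phloroglucinol carboxylates; the difference here lies in the substrate, a C-alkylated bis-malonate that must react at both ends. All Claisen steps are reversible, and the sequence should be pulled forward by distilling off EtOH and by formation of the aromatic polyphenoxide of each ring, which takes no part in retro-Claisen cleavage. The selectivity needed is C-acylation and annulation over O-acylation and over lactonisation of 3 to its own pyranone. It is secured by keeping 3 as its chelated sodium enolate, whose ester is a poor electrophile for its own enolate oxygen, and by the fact that enol and aryl esters from O-acylation are reopened by ethoxide, so that material drains to the C-acylated aromatic product. Each malonate unit is symmetric, so either order of the two bond formations and either orientation of 3 gives the same ring, and no stereocentre is formed. The ester from C1 of 3 stays on C1 of each ring, so every ring position of 5 is substituted and the central CH2 cannot be redistributed onto free ring carbons in the basic medium.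

**Step 3**
Reactants: 5 diethyl 3,3'-methylenebis(5-butanoyl-2,4,6-trihydroxybenzoate)
Product: 7 bis(3-butanoyl-2,4,6-trihydroxyphenyl)methane, via bis-benzoic acid 6 (not isolated)
Conditions: 2 M KOH (aq, degassed), 90 °C, Ar; then 6 M HCl to pH 1, 60 °C
Reagents that add atoms: none
Why: Ester saponification followed by protodecarboxylation of 2,4,6-trihydroxybenzoic acids, which lose CO2 readily through ipso protonation (beta-keto acid tautomer); C1 stays blocked as carboxylate during the basic stage and is freed only in acid, where the CH2 bridge should be stable.

**Step 4**
Reactants: 7 bis(3-butanoyl-2,4,6-trihydroxyphenyl)methane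
Product: 8 bis[3-butanoyl-5-(dimethylaminomethyl)-2,4,6-trihydroxyphenyl]methane
Conditions: CH2(NMe2)2 (2.5 equiv), EtOH, 0 °C to rt, Ar
Reagents that add atoms: bis(dimethylamino)methane, CN(C)CN(C)C
Why: Mannich aminomethylation: the acidic phenol protonates the aminal to the iminium ion, which substitutes the only free carbon (C1) of each electron-rich ring; at room temperature the Mannich base should not yet eliminate, and it is expected to separate as a zwitterionic solid.

**Step 5**
Reactants: 9 1-(2,4,6-trihydroxyphenyl)butan-1-one (butyrylphloroglucinol)
Product: 10 2-butanoyl-3,5-dihydroxy-4,4-dimethylcyclohexa-2,5-dien-1-one (butyrylfilicinic acid)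
Conditions: MeI (2.2 equiv), NaOMe (3 equiv), MeOH, 0 °C to rt; chromatography
Reagents that add atoms: iodomethane, CI
Why: C-alkylation of the phloroglucinol polyanion; after the first methylation the methylated carbon is the more electron-rich site, and the second methylation there gives the dearomatised vinylogous-acid anion, a weak nucleophile, so alkylation should largely stop at the gem-dimethyl stage.

**Step 6**
Reactants: 8 bis[3-butanoyl-5-(dimethylaminomethyl)-2,4,6-trihydroxyphenyl]methane; 10 2-butanoyl-3,5-dihydroxy-4,4-dimethylcyclohexa-2,5-dien-1-one (2.4 equiv)
Product: 11 bis{3-butanoyl-5-[(5-butanoyl-2,4-dihydroxy-3,3-dimethyl-6-oxocyclohexa-1,4-dien-1-yl)methyl]-2,4,6-trihydroxyphenyl}methane (target)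
Conditions: 1,4-dioxane, 90 °C, Ar sweep; then 0.5 M HCl wash
Reagents that add atoms: none
Why: Thermal loss of Me2NH from each phenolic Mannich base, assisted by the acidic 10, should give an ortho-quinone methide on ring B and ring C, which is trapped by Michael addition of the only nucleophilic ring carbon of 10 with rearomatisation; 10 is monofunctional, so its excess cannot cause oligomers, and the argon sweep removes the amine to limit base-induced bridge exchange.

## Compound list

1 | ethyl acetoacetate (ethyl 3-oxobutanoate) | CCOC(=O)CC(C)=O | starting material
2 | ethyl butyrate (ethyl butanoate) | CCCC(=O)OCC | starting material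
3 | ethyl 3,5-dioxooctanoate | CCCC(=O)CC(=O)CC(=O)OCC | intermediate
4 | tetraethyl propane-1,1,3,3-tetracarboxylate | CCOC(=O)C(CC(C(=O)OCC)C(=O)OCC)C(=O)OCC | starting material
5 | diethyl 3,3'-methylenebis(5-butanoyl-2,4,6-trihydroxybenzoate) | CCCC(=O)c1c(O)c(C(=O)OCC)c(O)c(Cc2c(O)c(C(=O)OCC)c(O)c(C(=O)CCC)c2O)c1O | intermediate
6 | 3,3'-methylenebis(5-butanoyl-2,4,6-trihydroxybenzoic acid) | CCCC(=O)c1c(O)c(C(=O)O)c(O)c(Cc2c(O)c(C(=O)O)c(O)c(C(=O)CCC)c2O)c1O | intermediate
7 | bis(3-butanoyl-2,4,6-trihydroxyphenyl)methane | CCCC(=O)c1c(O)cc(O)c(Cc2c(O)cc(O)c(C(=O)CCC)c2O)c1O | intermediate
8 | bis[3-butanoyl-5-(dimethylaminomethyl)-2,4,6-trihydroxyphenyl]methane | CCCC(=O)c1c(O)c(CN(C)C)c(O)c(Cc2c(O)c(CN(C)C)c(O)c(C(=O)CCC)c2O)c1O | intermediate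
9 | 1-(2,4,6-trihydroxyphenyl)butan-1-one (butyrylphloroglucinol) | CCCC(=O)c1c(O)cc(O)cc1O | starting material
10 | 2-butanoyl-3,5-dihydroxy-4,4-dimethylcyclohexa-2,5-dien-1-one (butyrylfilicinic acid) | CCCC(=O)C1=C(O)C(C)(C)C(O)=CC1=O | intermediate
11 | bis{3-butanoyl-5-[(5-butanoyl-2,4-dihydroxy-3,3-dimethyl-6-oxocyclohexa-1,4-dien-1-yl)methyl]-2,4,6-trihydroxyphenyl}methane (CNP0110234.0) | CCCC(=O)C1=C(O)C(C)(C)C(O)=C(Cc2c(O)c(Cc3c(O)c(CC4=C(O)C(C)(C)C(O)=C(C(=O)CCC)C4=O)c(O)c(C(=O)CCC)c3O)c(O)c(C(=O)CCC)c2O)C1=O | target

## Step count and least certain steps

Total: 6 steps. Longest linear sequence: 5 steps (steps 1, 2, 3, 4 and 6); step 5 is a one-step side branch.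

**Step 2 (key step).**
- *What may go wrong.* The malonate CH groups of 4 are deprotonated by ethoxide, and the esters of these enolates are poor acyl acceptors, so acylation by the stabilised enolate of 3 may stall. Meanwhile 3 can be used up by lactonisation to its pyranone or by retro-Claisen cleavage. 4 can also fragment by retro-Michael reaction, and annulation may stop after one ring. Lactonisation of a phenoxide of the first ring onto the second malonate unit is expected to be reversible and not harmful, since an aryl ester is the better acyl donor.
- *Fallback.* Set out from 9 and condense it with formaldehyde (0.5 equiv, with 9 in excess to hold back higher oligomers) under mild acid or base. Both free ring carbons of 9 are equivalent, so the dimer is 7 directly. The route is rejoined at 7; steps 1 to 3 are bypassed and no new compound is made.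

**Step 3.**
- *What may go wrong.* Hydrolysis of the chelated, electron-rich and doubly ortho-substituted esters may be slow as their phenoxides. Forcing the alkali then invites loss of butyryl groups by retro-Claisen cleavage and cleavage of the diarylmethane bridge.
- *Fallback.* Use an acid-labile blocking ester. Set out from 2 and 4: the dianion of tert-butyl acetoacetate is acylated with 2 to give tert-butyl 3,5-dioxooctanoate F1. F1 is condensed with 4 as in step 2, but with NaOt-Bu in toluene so that the alkoxide does not exchange the blocking ester, to give di-tert-butyl 3,3'-methylenebis(5-butanoyl-2,4,6-trihydroxybenzoate) F2. Treatment with CF3CO2H in CH2Cl2 at rt removes isobutene and CO2 without any alkali, and the route is rejoined at 7.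

**Step 5.**
- *What may go wrong.* Selectivity between geminal dimethylation, methylation at two different ring carbons and over-methylation may be poor, because all are C-alkylations of similar polyanions.
- *Fallback.* Set out from 9 and acylate it a second time (butanoyl chloride, AlCl3) to 1,1'-(2,4,6-trihydroxy-1,3-phenylene)bis(butan-1-one) F3, which has only one free ring carbon. MeI and NaOMe can then only give the gem-dimethyl compound 2,4-dibutanoyl-3,5-dihydroxy-6,6-dimethylcyclohexa-2,4-dien-1-one F4. Brief warming in aqueous H2SO4 removes one of the two equivalent butyryl groups by acid retro-Claisen cleavage, and the route is rejoined at 10.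

**Step 6.**
- *What may go wrong.* The coupling may stop at one end. The liberated amine may promote exchange of CH2 units between rings (retro-Mannich and rottlerone-type change), which gives mixtures of bridged oligomers. The ortho-quinone methide may also be trapped at oxygen or dimerise.
- *Fallback.* Reverse the polarity. Set out from 10 and aminomethylate it with CH2(NMe2)2 to 2-butanoyl-6-(dimethylaminomethyl)-3,5-dihydroxy-4,4-dimethylcyclohexa-2,5-dien-1-one F5. Heat F5 (2.2 equiv) with 7, which now serves as the bis-nucleophile through its two free ring carbons. Elimination from F5 is easier and needs lower temperature, and the route is rejoined at 11.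

## Further compounds

F0 | step 2 | none | none
F1 | step 3 | tert-butyl 3,5-dioxooctanoate | CCCC(=O)CC(=O)CC(=O)OC(C)(C)C
F2 | step 3 | di-tert-butyl 3,3'-methylenebis(5-butanoyl-2,4,6-trihydroxybenzoate) | CCCC(=O)c1c(O)c(C(=O)OC(C)(C)C)c(O)c(Cc2c(O)c(C(=O)OC(C)(C)C)c(O)c(C(=O)CCC)c2O)c1O
F3 | step 5 | 1,1'-(2,4,6-trihydroxy-1,3-phenylene)bis(butan-1-one) | CCCC(=O)c1c(O)cc(O)c(C(=O)CCC)c1O
F4 | step 5 | 2,4-dibutanoyl-3,5-dihydroxy-6,6-dimethylcyclohexa-2,4-dien-1-one | CCCC(=O)C1=C(O)C(C)(C)C(=O)C(C(=O)CCC)=C1O
F5 | step 6 | 2-butanoyl-6-(dimethylaminomethyl)-3,5-dihydroxy-4,4-dimethylcyclohexa-2,5-dien-1-one | CCCC(=O)C1=C(O)C(C)(C)C(O)=C(CN(C)C)C1=O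
A1 | alternative 1 | 4-hydroxy-6-(2-oxopentyl)-2H-pyran-2-one | CCCC(=O)CC1=CC(O)=CC(=O)O1
A2 | alternative 1 | 3,3'-methylenebis[4-hydroxy-6-(2-oxopentyl)-2H-pyran-2-one] | CCCC(=O)CC1=CC(O)=C(CC2=C(O)C=C(CC(=O)CCC)OC2=O)C(=O)O1
A3 | alternative 1 | bis(3-butanoyl-2,4,6-trihydroxyphenyl)methane (identical with 7) | CCCC(=O)c1c(O)cc(O)c(Cc2c(O)cc(O)c(C(=O)CCC)c2O)c1O
A4 | alternative 2 | bis[3-butanoyl-5-(4,4-dimethyl-3,5,7-trioxodecyl)-2,4,6-tris(methoxymethoxy)phenyl]methane | CCCC(=O)CC(=O)C(C)(C)C(=O)CCc1c(OCOC)c(Cc2c(OCOC)c(CCC(=O)C(C)(C)C(=O)CC(=O)CCC)c(OCOC)c(C(=O)CCC)c2OCOC)c(OCOC)c(C(=O)CCC)c1OCOC
A5 | alternative 2 | target tetramer as its hexakis(methoxymethyl) ether on rings B and C | CCCC(=O)C1=C(O)C(C)(C)C(O)=C(Cc2c(OCOC)c(Cc3c(OCOC)c(CC4=C(O)C(C)(C)C(O)=C(C(=O)CCC)C4=O)c(OCOC)c(C(=O)CCC)c3OCOC)c(OCOC)c(C(=O)CCC)c2OCOC)C1=O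
A6 | alternative 3 | 1,5-bis(triisopropylsilyloxy)penta-1,4-diyne | CC(C)[Si](OC#CCC#CO[Si](C(C)C)(C(C)C)C(C)C)(C(C)C)C(C)C
A7 | alternative 3 | 4-butanoyl-3-ethoxycyclobut-2-en-1-one | CCCC(=O)C1C(=O)C=C1OCC
A8 | alternative 3 | inner core as its bis(ethyl ether) bis(triisopropylsilyl ether) | CCCC(=O)c1c(O)c(Cc2c(O)c(C(=O)CCC)c(OCC)cc2O[Si](C(C)C)(C(C)C)C(C)C)c(O[Si](C(C)C)(C(C)C)C(C)C)cc1OCC
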